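**Retrosynthetic overview**

1. Target 16 comes from its O-TBS ether 15 by desilylation. Ether 15 is assembled in one flask from hydroxyquinolinone 6, aldehyde 13 and veprisine 9 by a chiral-acid-catalysed three-component domino Knoevenagel / inverse-electron-demand oxa-Diels–Alder reaction. This builds the central dihydropyran (ring A), three bonds (quinolinone C3–CH, CH–CH, O–CH) and all three stereocentres.
2. Enabling feature: ring A consists of the unit O–C4=C3 of a 4-oxy-2-quinolinone (the enol ether of a cyclic 1,3-dicarbonyl), the side-chain CH, and two ring-fusion carbons that are C3 and C4 of the dimethylpyran ring B. Ring A is therefore the cycloadduct of the 1-oxadiene O=C4–C3=CH–R, made in the flask from the acidic C3–H of 6 and an aldehyde, with the cis C3=C4 alkene of veprisine 9.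
3. Veprisine 9 comes from 6 and 3-methylbut-2-enal (Knoevenagel / oxa-6π). Quinolinone 6 comes from 2,3-dimethoxyaniline (N-methylation, Meldrum's acid, Friedel–Crafts closure). Aldehyde 13 comes from 2-methylpent-4-en-2-ol (silylation, ozonolysis).
4. Ring order: pyridone ring of 6, then pyran ring B (in 9), then pyran ring A (key step). Both quinolinone halves come from the single intermediate 6.

Key step: step 6

Remark: the (R)-enantiomer of the acid catalyst is assumed to shield the oxadiene face that leads to the (S,S,R) series; its antipode is equally available should the sense prove opposite.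

**Step 1**
Reactants: 1 2,3-dimethoxyaniline
Product: 3 N-methyl-2,3-dimethoxyaniline, via N-(methoxymethyl)-2,3-dimethoxyaniline 2 (not isolated)
Conditions: (CH2O)n, NaOMe, MeOH, reflux; then NaBH4, reflux
Reagents that add atoms: paraformaldehyde (as formaldehyde), C=O
Why: Reductive amination through the N-methoxymethyl aminal followed by NaBH4 reduction should stop at the secondary amine, because the aminal does not take up a second formaldehyde under these conditions.

**Step 2**
Reactants: 3 N-methyl-2,3-dimethoxyaniline; 4 Meldrum's acid (2,2-dimethyl-1,3-dioxane-4,6-dione)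
Product: 6 hydroxyquinolinone (4-hydroxy-7,8-dimethoxy-1-methylquinolin-2(1H)-one), via malonamic acid 5 (not isolated)
Conditions: neat, 90 °C; then Eaton's reagent (7.7 wt % P2O5 in MeSO3H, as solvent), 70 °C
Reagents that add atoms: none
Why: Aminolysis of Meldrum's acid with loss of acetone gives the malonamic acid, which should close by intramolecular Friedel–Crafts acylation at the only free ortho position (also para to a methoxy group), so one regioisomer is expected.

**Step 3**
Reactants: 6 hydroxyquinolinone; 7 3-methylbut-2-enal
Product: 9 veprisine (7,8-dimethoxy-2,2,6-trimethyl-2H-pyrano[3,2-c]quinolin-5(6H)-one), via oxatriene 8 (not isolated)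
Conditions: pyridine, 110 °C
Reagents that add atoms: none
Why: Knoevenagel condensation at the acidic C3–H followed by oxa-6π electrocyclisation of the 1-oxatriene through the C4 carbonyl (formal [3+3] annulation) is the established entry to 2,2-dimethyl-2H-pyrano[3,2-c]quinolin-5-ones.

**Step 4**
Reactants: 10 2-methylpent-4-en-2-ol
Product: 11 tert-butyldimethyl[(2-methylpent-4-en-2-yl)oxy]silane
Conditions: TBSOTf, 2,6-lutidine, CH2Cl2, 0 °C to rt
Reagents that add atoms: tert-butyldimethylsilyl triflate, CC(C)(C)[Si](C)(C)OS(=O)(=O)C(F)(F)F
Why: Silylation with the silyl triflate should protect the hindered tertiary alcohol; the TBS ether is there to block ionisation and cyclodehydration of the side chain under the acid of step 6, which would divert the oxadiene to 9.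

**Step 5**
Reactants: 11 tert-butyldimethyl[(2-methylpent-4-en-2-yl)oxy]silane
Product: 13 aldehyde 3-(tert-butyldimethylsilyloxy)-3-methylbutanal, via ozonide 12 (not isolated)
Conditions: O3, CH2Cl2, −78 °C; then PPh3, −78 °C to rt
Reagents that add atoms: ozone, [O-][O+]=O
Why: Ozonolysis of the terminal alkene with reductive work-up should give the β-silyloxy aldehyde under neutral conditions that avoid β-elimination.

**Step 6**
Reactants: 6 hydroxyquinolinone; 13 aldehyde 3-(tert-butyldimethylsilyloxy)-3-methylbutanal; 9 veprisine
Product: 15 O-tert-butyldimethylsilyl ether of target 16 (same skeleton and S/S/R configuration; side chain CH2C(CH3)2OTBS), via alkylidene-quinolinedione 14 (not isolated)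
Conditions: (R)-3,3'-bis(2,4,6-triisopropylphenyl)-1,1'-binaphthyl-2,2'-diyl N-triflylphosphoramide (10 mol %), 5 Å MS, CHCl3/PhCF3, −20 °C to rt; 9 (2 equiv), 13 (1.3 equiv), 6 added in portions
Reagents that add atoms: none
Why: Proposed new method: the acid should catalyse Knoevenagel condensation of the acidic C3–H of 6 with 13 to the 1-oxadiene 14 (O=C4–C3=CH–R), which, bound at the more basic amide oxygen as a contact ion pair in the chiral pocket, is attacked at its alkylidene carbon by C3 of the pyran ring of 9 (nucleophilic terminus of the dienyl ether O1–C10b=C4a–C4=C3) while the C4 carbonyl oxygen closes onto C4 of 9, where the quinolinone enol ether stabilises positive charge. The closest known reactions are the three-component domino Knoevenagel/hetero-Diels–Alder reaction of 4-hydroxyquinolin-2-ones with aldehydes and alkenes and the chiral N-triflylphosphoramide-catalysed [4+2] cycloaddition of in situ generated ortho-quinone methides with styrenes, which have not been combined on an alkylidene-quinolinedione. Ring A closes by an inverse-electron-demand oxa-[4+2] cycloaddition, suprafacial on both partners (in the stepwise limit, conjugate addition then 6-exo-trig capture of the vinylogous oxocarbenium ion by the enol oxygen). The two ring-fusion centres are cis because the alkene of 9 is locked Z in its ring; the side-chain centre follows from exo approach of 9 (gem-dimethyl carbon and quinolinone turned away from the dione) to the alkylidene isomer with the side chain anti to the C4 carbonyl, which places the side chain trans to the CMe2 carbon; the absolute sense is set by the chiral anion shielding one face of the oxadiene. The step needs angular rather than linear closure (C4=O, not the amide C2=O, as the oxygen terminus), secured by acid binding at the amide oxygen and the greater stability of the 2-quinolone product. It also needs 9 to out-compete a second molecule of 6, secured by portionwise addition of 6, excess 9 and the acid-reversibility of the 2:1 adduct.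

**Step 7**
Reactants: 15 O-tert-butyldimethylsilyl ether of target 16
Product: 16 target CNP0160874.2
Conditions: HF·pyridine, THF/pyridine, 0 °C to rt
Reagents that add atoms: none
Why: Fluoride-mediated Si–O cleavage (desilylation) under pyridine-buffered HF should free the tertiary alcohol without ionising the benzylic C–O bond of ring A, so the three stereocentres stay untouched.

**Compound list**

1 | 2,3-dimethoxyaniline | COc1cccc(N)c1OC | starting material
2 | N-(methoxymethyl)-2,3-dimethoxyaniline | COCNc1cccc(OC)c1OC | intermediate
3 | N-methyl-2,3-dimethoxyaniline | CNc1cccc(OC)c1OC | intermediate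
4 | Meldrum's acid (2,2-dimethyl-1,3-dioxane-4,6-dione) | CC1(C)OC(=O)CC(=O)O1 | starting material
5 | N-(2,3-dimethoxyphenyl)-N-methylmalonamic acid | CN(C(=O)CC(=O)O)c1cccc(OC)c1OC | intermediate
6 | 4-hydroxy-7,8-dimethoxy-1-methylquinolin-2(1H)-one | COc1ccc2c(O)cc(=O)n(C)c2c1OC | intermediate
7 | 3-methylbut-2-enal | CC(C)=CC=O | starting material
8 | 7,8-dimethoxy-1-methyl-3-(3-methylbut-2-en-1-ylidene)quinoline-2,4(1H,3H)-dione (oxatriene) | COc1ccc2c(c1OC)N(C)C(=O)C(=CC=C(C)C)C2=O | intermediate
9 | veprisine, 7,8-dimethoxy-2,2,6-trimethyl-2H-pyrano[3,2-c]quinolin-5(6H)-one | CC1(C)C=Cc2c(O1)c1ccc(OC)c(OC)c1n(C)c2=O | intermediate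
10 | 2-methylpent-4-en-2-ol | C=CCC(C)(C)O | starting material
11 | tert-butyldimethyl[(2-methylpent-4-en-2-yl)oxy]silane | C=CCC(C)(C)O[Si](C)(C)C(C)(C)C | intermediate
12 | 3-[2-(tert-butyldimethylsilyloxy)-2-methylpropyl]-1,2,4-trioxolane (racemic ozonide) | CC(C)(CC1OCOO1)O[Si](C)(C)C(C)(C)C | intermediate
13 | 3-(tert-butyldimethylsilyloxy)-3-methylbutanal | CC(C)(CC=O)O[Si](C)(C)C(C)(C)C | intermediate
14 | (Z)-3-[3-(tert-butyldimethylsilyloxy)-3-methylbutylidene]-7,8-dimethoxy-1-methylquinoline-2,4(1H,3H)-dione (side chain anti to the C4 carbonyl) | COc1ccc2c(c1OC)N(C)C(=O)/C(=C\CC(C)(C)O[Si](C)(C)C(C)(C)C)C2=O | intermediate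
15 | O-TBS ether of the target: cis-fused bis(dihydropyrano[3,2-c]quinolin-5-one), ring A C4 (S) bearing CH2C(CH3)2OTBS, C–C ring-fusion carbon (S), O-bearing ring-fusion carbon (R), both fusion H and the side chain on one face | COc1ccc2c3c(c(=O)n(C)c2c1OC)[C@@H](CC(C)(C)O[Si](C)(C)C(C)(C)C)[C@H]1[C@@H](O3)c2c(c3ccc(OC)c(OC)c3n(C)c2=O)OC1(C)C | intermediate
16 | CNP0160874.2: as 15 with a free 2-hydroxy-2-methylpropyl side chain; side-chain carbon (S), C–C ring-fusion carbon (S), O-bearing ring-fusion carbon (R) | COc1ccc2c3c(c(=O)n(C)c2c1OC)[C@@H](CC(C)(C)O)[C@H]1[C@@H](O3)c2c(c3ccc(OC)c(OC)c3n(C)c2=O)OC1(C)C | target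

**Step count**

Total: 7 steps. Longest linear sequence: 5 steps (steps 1, 2, 3, 6, 7) from 2,3-dimethoxyaniline.

**Steps most likely to fail**

Step 6. Possible failures are loss of enantiofacial control through a loosely ion-paired or uncatalysed background cycloaddition, erosion of exo/endo selectivity, capture of the oxadiene by a second molecule of 6, and acid-promoted ionisation of the side chain or dimerisation of 9. The fallback sets out from 6, 13 and 9 and uses the established achiral three-component domino Knoevenagel/hetero-Diels–Alder conditions (ethylenediammonium diacetate cat., MeCN, 60–80 °C). This should give 15 as the racemate, that is, together with the enantiomer of 15 F1. The two are then separated by preparative chromatography on a chiral stationary phase (amylose tris(3,5-dimethylphenylcarbamate), supercritical CO2/MeOH), and the route is rejoined at 15.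

Step 2. Possible failures are methanesulfonylation or O-demethylation of the electron-rich ring and decarboxylation of the malonamic acid before ring closure in the hot acidic medium. The fallback sets out from 3 and uses the classical thermal cyclocondensation with diethyl malonate in diphenyl ether at about 250 °C with removal of ethanol. It passes through ethyl N-(2,3-dimethoxyphenyl)-N-methylmalonamate F2, which closes thermally without strong acid, and returns to the route at 6.

Step 5. Possible failures are β-elimination of silanol from the aldehyde during ozonide reduction, over-oxidation, and loss of the volatile product on isolation. The fallback sets out from 11 and uses dihydroxylation (OsO4 cat., N-methylmorpholine N-oxide, acetone/H2O) to 4-(tert-butyldimethylsilyloxy)-4-methylpentane-1,2-diol F3. Glycol cleavage with NaIO4 on silica in CH2Cl2 then gives a solution of 13 that is used directly, returning to the route at 13.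

**Further compounds**

F1 | step 6 | enantiomer of 15 | COc1ccc2c3c(c(=O)n(C)c2c1OC)[C@H](CC(C)(C)O[Si](C)(C)C(C)(C)C)[C@@H]1[C@H](O3)c2c(c3ccc(OC)c(OC)c3n(C)c2=O)OC1(C)C
F2 | step 2 | ethyl N-(2,3-dimethoxyphenyl)-N-methylmalonamate | CCOC(=O)CC(=O)N(C)c1cccc(OC)c1OC
F3 | step 5 | 4-(tert-butyldimethylsilyloxy)-4-methylpentane-1,2-diol | CC(C)(CC(O)CO)O[Si](C)(C)C(C)(C)C
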